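**Plan**

- Retrosynthesis (chroman numbering for ring atoms throughout): the enol lactone is opened last; before that the C6–prenyl bond is cut, then the bond from ring carbon C8 to the β-carbon of the hexanoic chain together with the lactol O–C bond, then the C6–CH2 bond to the cyclobutylmethyl group.
- The cyclobutane is traced back to a cyclopentanone (ring contraction) and the benzopyranone to phloroglucinol.
- Forward: cyclopentanone → cyclobutane; phloroglucinol → benzopyranone ring; the two are joined by a Negishi coupling; the lactol ring closes in the key step and is oxidised to the lactone; C6 is prenylated with dearomatisation; the lactone is hydrolysed.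
- Feature that enables the key step: C8 is the only unsubstituted carbon of the benzene ring of the chroman-4-one. It sits between C7, which carries a free hydroxyl, and C8a, which carries the pyranone oxygen, so it is the nucleophile for the enal and the C7 hydroxyl then closes a six-membered lactol.
- Stereochemistry: the isopropenyl-bearing cyclobutane carbon comes from a rhodium/(R)-BINAP conjugate addition; its trans neighbour from ester equilibration; the side-chain centre from the prolinol silyl ether catalyst; the C6 quaternary centre from a chiral palladium catalyst.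

Key step: step 11

Assumption: the sense of induction of the (R,R)-bisphosphine in step 13 is taken by analogy with related phenol dearomatisations; if a first run shows the opposite sense, the (S,S) ligand is used in the same step.

**Step 1**
Reactants: 1 4,4-dimethylcyclopent-2-en-1-one; 2 isopropenylboronic acid pinacol ester
Product: 3 (4R)-3,3-dimethyl-4-(prop-1-en-2-yl)cyclopentan-1-one
Conditions: [RhCl(C2H4)2]2 (2.5 mol %), (R)-BINAP (6 mol %), KOH (0.5 equiv), 1,4-dioxane/H2O 10:1, 50 °C
Reagents that add atoms: none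
Why: Hayashi–Miyaura 1,4-addition, in which the isopropenyl–rhodium species inserts the enone from the face left open by (R)-BINAP (the opposite face to that giving (S)-3-arylcycloalkanones with (S)-BINAP), which should set the (R) centre next to the quaternary carbon before water releases the ketone.

**Step 2**
Reactants: 3 (4R)-3,3-dimethyl-4-(prop-1-en-2-yl)cyclopentan-1-one
Product: 5 (3R)-2-diazo-4,4-dimethyl-3-(prop-1-en-2-yl)cyclopentan-1-one, via trifluoroacetyl ketone 4 (not isolated)
Conditions: LiN(SiMe3)2, THF, −78 °C; CF3CO2CH2CF3, −78 °C; then MeSO2N3, Et3N, H2O (1 equiv), MeCN, 25 °C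
Reagents that add atoms: methanesulfonyl azide, CS(=O)(=O)N=[N+]=[N-]; 2,2,2-trifluoroethyl trifluoroacetate, O=C(OCC(F)(F)F)C(F)(F)F (its acyl group stays only in 4)
Why: Detrifluoroacetylative Regitz-type diazo transfer, in which the amide base should remove the unhindered proton of the α-methylene next to the isopropenyl-bearing carbon (the other α-methylene is shielded by the gem-dimethyl group), the enolate is C-acylated and the activated dicarbonyl passes its trifluoroacetyl group to the azide as the diazo group is installed.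

**Step 3**
Reactants: 5 (3R)-2-diazo-4,4-dimethyl-3-(prop-1-en-2-yl)cyclopentan-1-one
Product: 8 methyl (1R,2R)-3,3-dimethyl-2-(prop-1-en-2-yl)cyclobutane-1-carboxylate (trans), via cyclobutylketene 6 (not isolated), via cis ester 7 (not isolated)
Conditions: hν (medium-pressure Hg lamp, Pyrex), MeOH, 0 °C; then NaOMe, MeOH, 50 °C
Reagents that add atoms: methanol, CO
Why: Photochemical Wolff rearrangement of a cyclic α-diazo ketone contracts the five-membered ring to the ketene, methanol traps it as the ester, and methoxide equilibrates the α-carbon to the trans isomer in which the ester avoids the neighbouring isopropenyl group, so the second ring stereocentre is set under thermodynamic control relative to the first.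

**Step 4**
Reactants: 8 methyl (1R,2R)-3,3-dimethyl-2-(prop-1-en-2-yl)cyclobutane-1-carboxylate
Product: 9 [(1R,2R)-3,3-dimethyl-2-(prop-1-en-2-yl)cyclobutyl]methanol
Conditions: LiAlH4, Et2O, 0 °C
Reagents that add atoms: none
Why: Hydride reduction of the ester to the primary alcohol, which leaves the isolated alkene and both ring stereocentres untouched.

**Step 5**
Reactants: 9 [(1R,2R)-3,3-dimethyl-2-(prop-1-en-2-yl)cyclobutyl]methanol
Product: 10 (1R,2R)-1-(iodomethyl)-3,3-dimethyl-2-(prop-1-en-2-yl)cyclobutane
Conditions: I2, PPh3, imidazole, CH2Cl2, 0 → 25 °C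
Reagents that add atoms: iodine, II
Why: Appel-type iodination, in which iodide displaces the alkoxyphosphonium group by SN2 at the primary carbon, so no cyclobutylcarbinyl cation and no ring expansion can arise.

**Step 6**
Reactants: 11 phloroglucinol; 12 3-methylbut-2-enoic acid
Product: 13 5,7-dihydroxy-2,2-dimethylchroman-4-one
Conditions: P2O5, MeSO3H, 70 °C
Reagents that add atoms: none
Why: Friedel–Crafts acylation of phloroglucinol followed by oxa-Michael closure of the ortho phenol onto the aryl enone, with the threefold symmetry of phloroglucinol making the regiochemistry unambiguous.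

**Step 7**
Reactants: 13 5,7-dihydroxy-2,2-dimethylchroman-4-one
Product: 14 5-hydroxy-2,2-dimethyl-7-[(triisopropylsilyl)oxy]chroman-4-one
Conditions: iPr3SiCl, imidazole, DMF, 0 → 25 °C
Reagents that add atoms: chlorotriisopropylsilane, CC(C)[Si](Cl)(C(C)C)C(C)C
Why: Selective O-silylation, since the C5 hydroxyl is held in a hydrogen bond to the C4 carbonyl and only the C7 phenol reacts.

**Step 8**
Reactants: 14 5-hydroxy-2,2-dimethyl-7-[(triisopropylsilyl)oxy]chroman-4-one
Product: 15 5-hydroxy-6-iodo-2,2-dimethyl-7-[(triisopropylsilyl)oxy]chroman-4-one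
Conditions: BnMe3N[ICl2], CaCO3, CH2Cl2/MeOH 5:2, 25 °C
Reagents that add atoms: benzyltrimethylammonium dichloroiodate, C[N+](C)(C)Cc1ccccc1.Cl[I-]Cl
Why: Electrophilic aromatic iodination directed ortho to the free chelated C5 phenol, the site selectivity known for 5-hydroxy-7-alkoxy benzopyranones with this reagent, with CaCO3 taking up the acid formed.

**Step 9**
Reactants: 10 (1R,2R)-1-(iodomethyl)-3,3-dimethyl-2-(prop-1-en-2-yl)cyclobutane; 15 5-hydroxy-6-iodo-2,2-dimethyl-7-[(triisopropylsilyl)oxy]chroman-4-one
Product: 17 6-{[(1S,2R)-3,3-dimethyl-2-(prop-1-en-2-yl)cyclobutyl]methyl}-5-hydroxy-2,2-dimethyl-7-[(triisopropylsilyl)oxy]chroman-4-one, via alkylzinc iodide 16 (not isolated)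
Conditions: 10, Zn dust (activated with BrCH2CH2Br and Me3SiCl), LiCl, THF, 40 °C; then 15, Pd(OAc)2 (3 mol %), SPhos (6 mol %), THF, 25 → 40 °C
Reagents that add atoms: zinc, [Zn] (it stays only in 16)
Why: Negishi coupling, in which LiCl-assisted zinc insertion gives the primary alkylzinc iodide that transmetalates to the arylpalladium iodide formed at C6, the bulky biaryl phosphine favouring reductive elimination at the di-ortho-substituted carbon over β-hydride elimination, while alkylzinc halides are known to tolerate a hydrogen-bonded phenol.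

**Step 10**
Reactants: 17 6-{[(1S,2R)-3,3-dimethyl-2-(prop-1-en-2-yl)cyclobutyl]methyl}-5-hydroxy-2,2-dimethyl-7-[(triisopropylsilyl)oxy]chroman-4-one
Product: 18 6-{[(1S,2R)-3,3-dimethyl-2-(prop-1-en-2-yl)cyclobutyl]methyl}-5,7-dihydroxy-2,2-dimethylchroman-4-one
Conditions: Bu4NF, AcOH, THF, 0 °C
Reagents that add atoms: none
Why: Fluoride cleavage of the aryl silyl ether, buffered with acetic acid so that the acidic phenol is released without exposing the chromanone to free phenoxide.

**Step 11**
Reactants: 18 6-{[(1S,2R)-3,3-dimethyl-2-(prop-1-en-2-yl)cyclobutyl]methyl}-5,7-dihydroxy-2,2-dimethylchroman-4-one; 19 (E)-hex-2-enal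
Product: 21 (10R)-6-{[(1S,2R)-3,3-dimethyl-2-(prop-1-en-2-yl)cyclobutyl]methyl}-5,8-dihydroxy-2,2-dimethyl-10-propyl-2,3,9,10-tetrahydro-4H,8H-pyrano[2,3-f]chromen-4-one (lactol fused at C7–O and C8 of the chromanone, both anomers), via hydroxy aldehyde 20 (not isolated)
Conditions: (S)-α,α-diphenylprolinol trimethylsilyl ether (20 mol %), PhCO2H (20 mol %), toluene, 0 → 25 °C
Reagents that add atoms: none
Why: Condensation of 19 with the secondary amine gives the (E)-iminium ion, one face of which is shielded by the diphenyl(silyloxy)methyl group, and C8 of 18 adds to its β-carbon in a Friedel–Crafts-type conjugate addition, after which hydrolysis of the enamine releases the catalyst and hydroxy aldehyde 20. The closest known reaction type is the prolinol silyl ether-catalysed Friedel–Crafts alkylation and hemiacetalisation of naphthols and other electron-rich phenols with enals, which gives 4-substituted chroman-2-ols. The one ring formed, the six-membered lactol, closes by 6-exo-trig attack of the C7 hydroxyl on the aldehyde carbon. The new stereocentre on the chain is set by the catalyst alone: with the (S)-pyrrolidine the arene should approach the Re face of the β-carbon, which corresponds to the (R) configuration, the cyclobutane centres being too remote to interfere. The step needs site selectivity and enantioface selectivity; the first is secured because C8, flanked by the C7 hydroxyl and the pyranone oxygen on C8a and para to the C5 hydroxyl, is the only unsubstituted ring carbon and any oxa-Michael addition is reversible, the second by the catalyst. The anomeric mixture at the lactol carbon does not matter, since that carbon is oxidised in step 12.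

**Step 12**
Reactants: 21 the lactol of step 11
Product: 22 (10R)-6-{[(1S,2R)-3,3-dimethyl-2-(prop-1-en-2-yl)cyclobutyl]methyl}-5-hydroxy-2,2-dimethyl-10-propyl-2,3,9,10-tetrahydro-4H,8H-pyrano[2,3-f]chromene-4,8-dione (dihydrocoumarin-type lactone)
Conditions: pyridinium chlorochromate (C5H5NH)[CrO3Cl], NaOAc, 4 Å molecular sieves, CH2Cl2, 25 °C
Reagents that add atoms: none
Why: Chromate oxidation of the cyclic hemiacetal to the lactone, the usual follow-up for chroman-2-ols from this cascade, under which the chelated C5 phenol and the 1,1-disubstituted alkene should be inert.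

**Step 13**
Reactants: 22 the lactone of step 12; 23 3-methylbut-2-en-1-yl acetate (prenyl acetate)
Product: 24 (6S,10R)-6-{[(1S,2R)-3,3-dimethyl-2-(prop-1-en-2-yl)cyclobutyl]methyl}-2,2-dimethyl-6-(3-methylbut-2-en-1-yl)-10-propyl-2,3,9,10-tetrahydro-4H,8H-pyrano[2,3-f]chromene-4,5,8(6H)-trione
Conditions: Pd2(dba)3·CHCl3 (2.5 mol %), N,N'-[(1R,2R)-cyclohexane-1,2-diyl]bis[2-(diphenylphosphanyl)benzamide] (7.5 mol %), Cs2CO3, 1,4-dioxane, 25 °C
Reagents that add atoms: none
Why: Tsuji–Trost allylic alkylation used as a dearomatisation, in which the phenoxide of the C5 hydroxyl attacks the unsubstituted terminus of the π-prenyl palladium complex through C6 (the C7 oxygen being masked in the lactone), reversible O-allylation drains into the C-alkylated dienone, and the chiral pocket of the bisphosphine is relied on to choose the face of C6 and so set the quaternary centre.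

**Step 14**
Reactants: 24 the dearomatised prenyl lactone of step 13
Product: 25 (3R)-3-[(6R)-6-{[(1S,2R)-3,3-dimethyl-2-(prop-1-en-2-yl)cyclobutyl]methyl}-5-hydroxy-2,2-dimethyl-6-(3-methylbut-2-en-1-yl)-4,7-dioxo-3,4,6,7-tetrahydro-2H-chromen-8-yl]hexanoic acid (CNP0358381.1)
Conditions: LiOH, THF/H2O 3:1, 0 °C; then 1 M HCl
Reagents that add atoms: water, O
Why: Saponification of the enol lactone, the most electrophilic acyl group present, frees the carboxylic acid and the C7 enol, which tautomerises to the C7-oxo/C5-enol form hydrogen-bonded to the C4 carbonyl without touching any stereocentre (the C6 descriptor changes from S to R only because the ranking of its neighbours changes).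

**Compound list**

1 | 4,4-dimethylcyclopent-2-en-1-one | CC1(C)C=CC(=O)C1 | starting material
2 | isopropenylboronic acid pinacol ester | C=C(C)B1OC(C)(C)C(C)(C)O1 | starting material
3 | (4R)-3,3-dimethyl-4-(prop-1-en-2-yl)cyclopentan-1-one | C=C(C)[C@H]1CC(=O)CC1(C)C | intermediate
4 | (3R)-4,4-dimethyl-3-(prop-1-en-2-yl)-2-(trifluoroacetyl)cyclopentan-1-one (formed as its lithium enolate, C2 unassigned) | C=C(C)[C@H]1C(C(=O)C(F)(F)F)C(=O)CC1(C)C | intermediate
5 | (3R)-2-diazo-4,4-dimethyl-3-(prop-1-en-2-yl)cyclopentan-1-one | C=C(C)[C@H]1C(=[N+]=[N-])C(=O)CC1(C)C | intermediate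
6 | [(2R)-3,3-dimethyl-2-(prop-1-en-2-yl)cyclobutylidene]methanone (ketene) | C=C(C)[C@H]1C(=C=O)CC1(C)C | intermediate
7 | methyl (1S,2R)-3,3-dimethyl-2-(prop-1-en-2-yl)cyclobutane-1-carboxylate (cis) | C=C(C)[C@H]1[C@@H](C(=O)OC)CC1(C)C | intermediate
8 | methyl (1R,2R)-3,3-dimethyl-2-(prop-1-en-2-yl)cyclobutane-1-carboxylate (trans) | C=C(C)[C@H]1[C@H](C(=O)OC)CC1(C)C | intermediate
9 | [(1R,2R)-3,3-dimethyl-2-(prop-1-en-2-yl)cyclobutyl]methanol | C=C(C)[C@H]1[C@H](CO)CC1(C)C | intermediate
10 | (1R,2R)-1-(iodomethyl)-3,3-dimethyl-2-(prop-1-en-2-yl)cyclobutane | C=C(C)[C@H]1[C@H](CI)CC1(C)C | intermediate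
11 | phloroglucinol | Oc1cc(O)cc(O)c1 | starting material
12 | 3-methylbut-2-enoic acid | CC(C)=CC(=O)O | starting material
13 | 5,7-dihydroxy-2,2-dimethylchroman-4-one | CC1(C)CC(=O)c2c(O)cc(O)cc2O1 | intermediate
14 | 5-hydroxy-2,2-dimethyl-7-[(triisopropylsilyl)oxy]chroman-4-one | CC1(C)CC(=O)c2c(O)cc(O[Si](C(C)C)(C(C)C)C(C)C)cc2O1 | intermediate
15 | 5-hydroxy-6-iodo-2,2-dimethyl-7-[(triisopropylsilyl)oxy]chroman-4-one | CC1(C)CC(=O)c2c(O)c(I)c(O[Si](C(C)C)(C(C)C)C(C)C)cc2O1 | intermediate
16 | {[(1R,2R)-3,3-dimethyl-2-(prop-1-en-2-yl)cyclobutyl]methyl}zinc iodide | C=C(C)[C@H]1[C@H](C[Zn]I)CC1(C)C | intermediate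
17 | 6-{[(1S,2R)-3,3-dimethyl-2-(prop-1-en-2-yl)cyclobutyl]methyl}-5-hydroxy-2,2-dimethyl-7-[(triisopropylsilyl)oxy]chroman-4-one | C=C(C)[C@H]1[C@H](Cc2c(O)c3C(=O)CC(C)(C)Oc3cc2O[Si](C(C)C)(C(C)C)C(C)C)CC1(C)C | intermediate
18 | 6-{[(1S,2R)-3,3-dimethyl-2-(prop-1-en-2-yl)cyclobutyl]methyl}-5,7-dihydroxy-2,2-dimethylchroman-4-one | C=C(C)[C@H]1[C@H](Cc2c(O)cc3OC(C)(C)CC(=O)c3c2O)CC1(C)C | intermediate
19 | (E)-hex-2-enal | CCC/C=C/C=O | starting material
20 | (3R)-3-[6-{[(1S,2R)-3,3-dimethyl-2-(prop-1-en-2-yl)cyclobutyl]methyl}-5,7-dihydroxy-2,2-dimethyl-4-oxochroman-8-yl]hexanal | C=C(C)[C@H]1[C@H](Cc2c(O)c([C@H](CCC)CC=O)c3OC(C)(C)CC(=O)c3c2O)CC1(C)C | intermediate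
21 | (10R)-6-{[(1S,2R)-3,3-dimethyl-2-(prop-1-en-2-yl)cyclobutyl]methyl}-5,8-dihydroxy-2,2-dimethyl-10-propyl-2,3,9,10-tetrahydro-4H,8H-pyrano[2,3-f]chromen-4-one (both anomers) | C=C(C)[C@H]1[C@H](Cc2c(O)c3C(=O)CC(C)(C)Oc3c4[C@H](CCC)CC(O)Oc24)CC1(C)C | intermediate
22 | (10R)-6-{[(1S,2R)-3,3-dimethyl-2-(prop-1-en-2-yl)cyclobutyl]methyl}-5-hydroxy-2,2-dimethyl-10-propyl-2,3,9,10-tetrahydro-4H,8H-pyrano[2,3-f]chromene-4,8-dione | C=C(C)[C@H]1[C@H](Cc2c(O)c3C(=O)CC(C)(C)Oc3c4[C@H](CCC)CC(=O)Oc24)CC1(C)C | intermediate
23 | 3-methylbut-2-en-1-yl acetate | CC(C)=CCOC(C)=O | starting material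
24 | (6S,10R)-6-{[(1S,2R)-3,3-dimethyl-2-(prop-1-en-2-yl)cyclobutyl]methyl}-2,2-dimethyl-6-(3-methylbut-2-en-1-yl)-10-propyl-2,3,9,10-tetrahydro-4H,8H-pyrano[2,3-f]chromene-4,5,8(6H)-trione | C=C(C)[C@H]1[C@H](C[C@]2(CC=C(C)C)C3=C([C@H](CCC)CC(=O)O3)C4=C(C(=O)CC(C)(C)O4)C2=O)CC1(C)C | intermediate
25 | (3R)-3-[(6R)-6-{[(1S,2R)-3,3-dimethyl-2-(prop-1-en-2-yl)cyclobutyl]methyl}-5-hydroxy-2,2-dimethyl-6-(3-methylbut-2-en-1-yl)-4,7-dioxo-3,4,6,7-tetrahydro-2H-chromen-8-yl]hexanoic acid | C=C(C)[C@H]1[C@H](C[C@]2(CC=C(C)C)C(=O)C([C@H](CCC)CC(=O)O)=C3OC(C)(C)CC(=O)C3=C2O)CC1(C)C | target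

Total step count: 14. Longest linear sequence: 11 steps (steps 1–5, then 9–14).

**Steps most likely to fail**

Step 13. The prenyl group may end up on the phenol oxygen or be attached through its substituted terminus, and the catalyst may discriminate the two faces of C6 poorly, so that both configurations of the quaternary centre form. The fallback sets out from lactone 22 and comes back at target 25. The lactone is first opened with LiOH in aqueous THF to (3R)-3-[6-{[(1S,2R)-3,3-dimethyl-2-(prop-1-en-2-yl)cyclobutyl]methyl}-5,7-dihydroxy-2,2-dimethyl-4-oxochroman-8-yl]hexanoic acid F1. Its trianion is then alkylated in the classical manner for acylphloroglucinols with prenyl bromide in aqueous KOH at 0 °C, the carbon C6 between two oxygenated carbons being alkylated with dearomatisation. This gives 25 together with the C6 epimer of 25 F2, and 25 is separated by preparative HPLC.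

Step 1. Insertion of the enone next to the quaternary carbon may be slow, so that protodeboronation of the alkenylboronate outruns addition, or the enantioface selection may be eroded. The fallback sets out from enone 1 and comes back at ketone 3. Copper-catalysed addition of CH2=C(CH3)MgBr (CuBr·SMe2, THF, −40 °C) gives racemic 3,3-dimethyl-4-(prop-1-en-2-yl)cyclopentan-1-one F3. Addition of lithiated (S)-N,S-dimethyl-S-phenylsulfoximine gives diastereomeric β-hydroxy sulfoximines, from which (4R)-3,3-dimethyl-1-{[(S)-N-methyl-S-phenylsulfonimidoyl]methyl}-4-(prop-1-en-2-yl)cyclopentan-1-ol F4, the adduct of the (R)-ketone, is separated by chromatography. Thermolysis in refluxing toluene reverses the addition and releases 3.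

Step 9. The alkylzinc may be protonated by the free phenol before it transmetalates, or reductive elimination at the hindered carbon may lag so that the aryl iodide is simply reduced. The fallback sets out from iodide 10 (with aryl iodide 15) and comes back at 17. Iodine–lithium exchange of 10 with t-BuLi in Et2O at −78 °C and capture with B-methoxy-9-borabicyclo[3.3.1]nonane gives lithium {[(1R,2R)-3,3-dimethyl-2-(prop-1-en-2-yl)cyclobutyl]methyl}(methoxy)-9-borabicyclo[3.3.1]nonan-9-uide F5. This is coupled with 15 in a B-alkyl Suzuki–Miyaura reaction (PdCl2(dppf), aqueous K3PO4, DMF, 25 °C), conditions under which the phenol is only deprotonated.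

**Further compounds**

F1 | step 13 | (3R)-3-[6-{[(1S,2R)-3,3-dimethyl-2-(prop-1-en-2-yl)cyclobutyl]methyl}-5,7-dihydroxy-2,2-dimethyl-4-oxochroman-8-yl]hexanoic acid | C=C(C)[C@H]1[C@H](Cc2c(O)c([C@H](CCC)CC(=O)O)c3OC(C)(C)CC(=O)c3c2O)CC1(C)C
F2 | step 13 | (3R)-3-[(6S)-6-{[(1S,2R)-3,3-dimethyl-2-(prop-1-en-2-yl)cyclobutyl]methyl}-5-hydroxy-2,2-dimethyl-6-(3-methylbut-2-en-1-yl)-4,7-dioxo-3,4,6,7-tetrahydro-2H-chromen-8-yl]hexanoic acid (C6 epimer of 25) | C=C(C)[C@H]1[C@H](C[C@@]2(CC=C(C)C)C(=O)C([C@H](CCC)CC(=O)O)=C3OC(C)(C)CC(=O)C3=C2O)CC1(C)C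
F3 | step 1 | racemic 3,3-dimethyl-4-(prop-1-en-2-yl)cyclopentan-1-one | C=C(C)C1CC(=O)CC1(C)C
F4 | step 1 | (4R)-3,3-dimethyl-1-{[(S)-N-methyl-S-phenylsulfonimidoyl]methyl}-4-(prop-1-en-2-yl)cyclopentan-1-ol (sulfoximinylmethyl group trans to isopropenyl) | C=C(C)[C@H]1C[C@](O)(C[S@@](=O)(=NC)c2ccccc2)CC1(C)C
F5 | step 9 | lithium {[(1R,2R)-3,3-dimethyl-2-(prop-1-en-2-yl)cyclobutyl]methyl}(methoxy)-9-borabicyclo[3.3.1]nonan-9-uide | C=C(C)[C@H]1[C@H](C[B-]2(OC)C3CCCC2CCC3)CC1(C)C.[Li+]
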